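Each quinone ring is numbered C1 (C=O flanked by C2 and C6), C2 (OH), C3 (CH3), C4 (C=O), C5 (inter-ring bond) and C6 (CH2CH2Ph). The two C2–OH groups are taken back to C2–H. In the resulting 5,5'-biquinone, C2=C3 is the only trisubstituted ring alkene and C2 the only unsubstituted enone β-carbon. The key step exploits this by epoxidizing C2=C3 of both rings with alkaline H2O2 in one operation, leaving the tetrasubstituted C5=C6 bonds alone. Acid then turns each oxirane into the C2 enol. The precursor is a symmetrical biquinone made by ortho–ortho coupling of a 4-methoxyphenol with one free ortho position.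

Key step: step 6

Assumption: the target carries no stereodescriptor, so the hindered biaryl axis is taken as racemic; 14 is expected as a mixture of diastereomers (ring to ring and ring to axis) that is carried on as such, since step 7 removes all four stereocentres.

Step 1
Reactants: 1 4-methoxy-2-methylphenol; 2 acetic anhydride
Product: 3 4-methoxy-2-methylphenyl acetate
Conditions: Ac2O, pyridine, rt
Reagents that add atoms: acetic anhydride, CC(=O)OC(C)=O
Why: Pyridine-mediated O-acetylation of the phenol turns the OH from the strongest into a weak ring donor, so that the methoxy group alone decides the site of the next step.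

Step 2
Reactants: 3 4-methoxy-2-methylphenyl acetate; 4 phenylacetyl chloride
Product: 5 4-methoxy-2-methyl-5-(phenylacetyl)phenyl acetate
Conditions: SnCl4, CH2Cl2, 0 °C to rt
Reagents that add atoms: phenylacetyl chloride, O=C(Cl)Cc1ccccc1
Why: Friedel–Crafts acylation is directed ortho by the methoxy group, where the position para to CH3 is open while the other ortho site is wedged between OCH3 and CH3, and SnCl4 is mild enough to spare the aryl acetate and the methyl ether.

Step 3
Reactants: 5 4-methoxy-2-methyl-5-(phenylacetyl)phenyl acetate
Product: 7 4-methoxy-2-methyl-5-(2-phenylethyl)phenol, via reduced aryl acetate 6 (not isolated)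
Conditions: Et3SiH, CF3CO2H, rt; evaporate; then K2CO3, MeOH, rt, N2
Reagents that add atoms: none
Why: Ionic hydrogenation, in which the protonated aryl ketone and then the benzylic cation (stabilized by ortho OCH3 and para CH3) each take hydride from the silane, should reduce C=O to CH2 without touching the ester, after which carbonate-catalysed methanolysis of the aryl acetate frees the phenol in the same flask.

Step 4
Reactants: 7 4-methoxy-2-methyl-5-(2-phenylethyl)phenol (two molecules)
Product: 8 5,5'-dimethoxy-3,3'-dimethyl-6,6'-bis(2-phenylethyl)biphenyl-2,2'-diol (racemic axis)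
Conditions: FeCl3 (anhydrous, 1.1 equiv per phenol) on SiO2, CH2Cl2, rt, N2
Reagents that add atoms: none
Why: Oxidative phenol coupling by one-electron oxidation with trivalent iron gives a phenoxyl radical with spin at C2, C4 and C6, of which C2 carries CH3 and C4 carries OCH3, so the only carbon that can form a C–C bond and rearomatize is C6 and the 2,2'-biphenol should result.

Step 5
Reactants: 8 5,5'-dimethoxy-3,3'-dimethyl-6,6'-bis(2-phenylethyl)biphenyl-2,2'-diol; 9 water
Product: 11 5,5'-bi[3-methyl-6-(2-phenylethyl)-1,4-benzoquinone], via mono-quinone 10 (not isolated)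
Conditions: (NH4)2Ce(NO3)6, MeCN/H2O, 0 °C
Reagents that add atoms: water, O
Why: Oxidative demethylation of a p-methoxyphenol by tetravalent cerium proceeds through a phenoxenium ion that water captures at the methoxy-bearing carbon, and the hemiketal loses methanol to leave the quinone carbonyl, once in each ring.

Step 6
Reactants: 11 5,5'-bi[3-methyl-6-(2-phenylethyl)-1,4-benzoquinone]; 12 hydrogen peroxide
Product: 14 bis(2,3-epoxide) of 11, each oxirane cis-fused, drawn as (2R,3S,2'R,3'S), racemic, via mono-epoxide 13 (not isolated)
Conditions: 30% aq. H2O2 (excess), Na2CO3, 1,4-dioxane/H2O, 0 °C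
Reagents that add atoms: hydrogen peroxide, OO
Why: In this Weitz–Scheffer nucleophilic epoxidation, hydroperoxide anion adds to C2, the only unsubstituted enone β-carbon (β to the C4 carbonyl), and the resulting C3 enolate attacks the proximal peroxide oxygen and expels hydroxide. The closest known reaction type is the alkaline H2O2 epoxidation of 2-methyl-1,4-quinones such as 2-methyl-1,4-naphthoquinone. Each oxirane closes by a 3-exo-tet displacement at oxygen by the enolate carbon C3, so the C2–O bond forms first and the C3–O bond second. C2 and C3 of each ring are set together by the ring itself, since an oxirane on a six-membered ring can only be cis-fused; the relation between the two rings and to the biaryl axis is left uncontrolled because step 7 deletes all four centres. The selectivity needed is for C2=C3 over C5=C6, and the substrate secures it: both carbons of C5=C6 are substituted and screened by the neighbouring ring and the phenethyl chain, whereas C2 is open. Na2CO3 at 0 °C should keep the medium too weakly basic to open the oxiranes or attack the carbonyl groups, and excess peroxide should carry mono-epoxide 13 on to 14.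

Step 7
Reactants: 14 bis(2,3-epoxide) of 11
Product: 16 5,5'-bi[2-hydroxy-3-methyl-6-(2-phenylethyl)-1,4-benzoquinone], via half-isomerized mono-epoxide 15 (not isolated)
Conditions: conc. H2SO4, 0 °C, a few minutes; then ice–water
Reagents that add atoms: none
Why: Acid-catalysed isomerization of a 2,3-epoxy-1,4-dione to a 2-hydroxyquinone opens the protonated oxirane at the tertiary C3–O bond and restores C2=C3 by loss of the C2 proton with the oxygen kept on C2, so all four stereocentres vanish and every diastereomer of 14 converges on 16, the short cold contact being chosen to spare the phenyl rings from sulfonation.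

Compound list

1 | 4-methoxy-2-methylphenol | COc1ccc(O)c(C)c1 | starting material
2 | acetic anhydride | CC(=O)OC(C)=O | starting material
3 | 4-methoxy-2-methylphenyl acetate | CC(=O)Oc1ccc(OC)cc1C | intermediate
4 | phenylacetyl chloride | O=C(Cl)Cc1ccccc1 | starting material
5 | 4-methoxy-2-methyl-5-(phenylacetyl)phenyl acetate | CC(=O)Oc1cc(C(=O)Cc2ccccc2)c(OC)cc1C | intermediate
6 | 4-methoxy-2-methyl-5-(2-phenylethyl)phenyl acetate (formed in the flask, not isolated) | CC(=O)Oc1cc(CCc2ccccc2)c(OC)cc1C | intermediate
7 | 4-methoxy-2-methyl-5-(2-phenylethyl)phenol | COc1cc(C)c(O)cc1CCc1ccccc1 | intermediate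
8 | 5,5'-dimethoxy-3,3'-dimethyl-6,6'-bis(2-phenylethyl)biphenyl-2,2'-diol, racemic axis | COc1cc(C)c(O)c(-c2c(O)c(C)cc(OC)c2CCc2ccccc2)c1CCc1ccccc1 | intermediate
9 | water | O | starting material
10 | 3-[2-hydroxy-5-methoxy-3-methyl-6-(2-phenylethyl)phenyl]-5-methyl-2-(2-phenylethyl)-1,4-benzoquinone (formed in the flask, not isolated) | COc1cc(C)c(O)c(C2=C(CCc3ccccc3)C(=O)C=C(C)C2=O)c1CCc1ccccc1 | intermediate
11 | 5,5'-bi[3-methyl-6-(2-phenylethyl)-1,4-benzoquinone] (ring numbering of the overview; C2–H, C3–CH3) | CC1=CC(=O)C(CCc2ccccc2)=C(C2=C(CCc3ccccc3)C(=O)C=C(C)C2=O)C1=O | intermediate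
12 | hydrogen peroxide | OO | starting material
13 | mono(2,3-epoxide) of 11, oxirane cis-fused, drawn (2R,3S), racemic (formed in the flask, not isolated) | C[C@]12O[C@H]1C(=O)C(CCc1ccccc1)=C(C2=O)C1=C(CCc2ccccc2)C(=O)C=C(C)C1=O | intermediate
14 | 5,5'-bi[2,3-epoxy-3-methyl-6-(2-phenylethyl)cyclohex-5-ene-1,4-dione], both oxiranes cis-fused, drawn (2R,3S,2'R,3'S), racemic; the other ring-to-ring and ring-to-axis diastereomers serve equally | C[C@]12O[C@H]1C(=O)C(CCc1ccccc1)=C(C2=O)C1=C(CCc2ccccc2)C(=O)[C@@H]2O[C@]2(C)C1=O | intermediate
15 | biaryl with one ring as in 14 (cis-fused 2,3-epoxide, drawn (2R,3S), racemic) and one ring as in 16 (formed in the flask, not isolated) | C[C@]12O[C@H]1C(=O)C(CCc1ccccc1)=C(C2=O)C1=C(CCc2ccccc2)C(=O)C(O)=C(C)C1=O | intermediate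
16 | 5,5'-bi[2-hydroxy-3-methyl-6-(2-phenylethyl)-1,4-benzoquinone] | CC1=C(O)C(=O)C(CCc2ccccc2)=C(C2=C(CCc3ccccc3)C(=O)C(O)=C(C)C2=O)C1=O | target

Total step count: 7. Longest linear sequence: 7 steps (1 to 16).

Steps most likely to fail

1. Step 6 (key step). Hydroxide or hydroperoxide may attack the carbonyl carbons of the crowded biquinone (ring cleavage or contraction) faster than the second ring is epoxidized, or the reaction may stall after one ring for lack of solubility. The fallback oxygenates C2 by conjugate addition of acetate instead of peroxide. Setting out from 11, Thiele–Winter acetoxylation (Ac2O, BF3·OEt2, rt) should add acetate at the free C2 of each ring and acetylate the resulting hydroquinones, giving 2,2',4,4',5,5'-hexaacetoxy-3,3'-dimethyl-6,6'-bis(2-phenylethyl)biphenyl F1. NaOMe in MeOH under N2 would remove the six acetyl groups to give 3,3'-dimethyl-6,6'-bis(2-phenylethyl)biphenyl-2,2',4,4',5,5'-hexol F2. Admitting air then oxidizes each 1,2,4-trihydroxyarene to the 2-hydroxyquinone, and the route is rejoined at 16.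

2. Step 4. The phenoxyl radical may couple through oxygen, or the electron-rich biphenol may be oxidized further, instead of clean formation of the hindered C6–C6' bond. The fallback builds the biaryl bond by reductive coupling of an aryl halide. Setting out from 7, ortho-iodination (N-iodosuccinimide, cat. TsOH, MeCN, 0 °C) at the same single free ortho position should give 2-iodo-4-methoxy-6-methyl-3-(2-phenylethyl)phenol F3. O-Methylation (MeI, K2CO3, acetone) gives 1-iodo-2,5-dimethoxy-3-methyl-6-(2-phenylethyl)benzene F4. Ullmann homocoupling (Cu powder, DMF, 150 °C) gives 2,2',5,5'-tetramethoxy-3,3'-dimethyl-6,6'-bis(2-phenylethyl)biphenyl F5. Oxidative demethylation of both hydroquinone dimethyl ether rings with (NH4)2Ce(NO3)6 in MeCN/H2O then leads directly to 11, where the route is rejoined.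

3. Step 7. In concentrated acid the phenyl rings may be sulfonated, or the phenethyl arene may cyclize onto a protonated quinone carbonyl, in competition with oxirane opening. The fallback replaces the cationic opening by an anionic one. Setting out from 14, aqueous NaOH in 1,4-dioxane under N2 at 0 °C should remove the C2 proton (acidified by the C1 carbonyl) and expel the C3 oxygen as alkoxide in a β-elimination, giving the disodium salt of 16 F6. Acidification with dilute HCl returns the route at 16.

Further compounds

F1 | step 6 | 2,2',4,4',5,5'-hexaacetoxy-3,3'-dimethyl-6,6'-bis(2-phenylethyl)biphenyl | CC(=O)Oc1c(C)c(OC(C)=O)c(-c2c(OC(C)=O)c(C)c(OC(C)=O)c(OC(C)=O)c2CCc2ccccc2)c(CCc2ccccc2)c1OC(C)=O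
F2 | step 6 | 3,3'-dimethyl-6,6'-bis(2-phenylethyl)biphenyl-2,2',4,4',5,5'-hexol | Cc1c(O)c(O)c(CCc2ccccc2)c(-c2c(O)c(C)c(O)c(O)c2CCc2ccccc2)c1O
F3 | step 4 | 2-iodo-4-methoxy-6-methyl-3-(2-phenylethyl)phenol | COc1cc(C)c(O)c(I)c1CCc1ccccc1
F4 | step 4 | 1-iodo-2,5-dimethoxy-3-methyl-6-(2-phenylethyl)benzene | COc1cc(C)c(OC)c(I)c1CCc1ccccc1
F5 | step 4 | 2,2',5,5'-tetramethoxy-3,3'-dimethyl-6,6'-bis(2-phenylethyl)biphenyl | COc1cc(C)c(OC)c(-c2c(OC)c(C)cc(OC)c2CCc2ccccc2)c1CCc1ccccc1
F6 | step 7 | disodium salt of 16 | [Na+].[Na+].CC1=C([O-])C(=O)C(CCc2ccccc2)=C(C2=C(CCc3ccccc3)C(=O)C([O-])=C(C)C2=O)C1=O
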